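**Retrosynthetic overview**

1. Upper unit: rings A (benzo), C (pyran), B (catechol). Lower unit: rings D (benzo), F (pyran), E (catechol). The last operations remove one silyl and five benzyl ethers.
2. The 3-hydroxyls of rings C and F and the C4 hydrogen of ring C come from one double hydroboration–oxidation of a bis-flav-3-ene. Each addition is syn and anti to the C2 aryl group, which also places ring D trans to the 3-hydroxyl at C4 of ring C.
3. Key disconnection: ring F is opened at C4–C4a (ring D) and ring C at C4–C4a (ring A). Both rings close together, and last, in one double 6-endo-dig hydroarylation of a diyne; rings A, B, D and E are bought as arenes.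
4. Enabling feature: C4a of ring D (and of ring A) is ortho to the pyran oxygen O1 and para to the C7 oxygen of a resorcinol ring. C4 of ring F is a bare CH2 (a terminal alkyne carbon), and C4 of ring C is bonded to C6 of ring D (an arylalkyne carbon, made by Sonogashira coupling).
5. The two C2 stereocentres come from copper-catalysed enantioselective propargylic etherification of two phenols (O1 of ring A, O1 of ring D) with one racemic propargylic carbonate.

Key step: step 7

Assumption: the (R,R) enantiomer of Ph-pybox is taken to give the (S)-configured ethers (its mirror image is used if the sense of induction is the opposite), and 4-iodoresorcinol is taken as purchasable.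

**Step 1**
Reactants: 1 3,4-bis(benzyloxy)benzaldehyde; 2 ethynylmagnesium bromide
Product: 3 rac-1-[3,4-bis(benzyloxy)phenyl]prop-2-yn-1-ol
Conditions: THF, 0 °C; aq NH4Cl
Reagents that add atoms: none
Why: Addition of an alkynyl Grignard reagent to an aromatic aldehyde is dependable, and the carbinol centre is left racemic on purpose because the etherifications of steps 3 and 6 are enantioconvergent.

**Step 2**
Reactants: 3 rac-1-[3,4-bis(benzyloxy)phenyl]prop-2-yn-1-ol
Product: 4 rac-1-[3,4-bis(benzyloxy)phenyl]prop-2-yn-1-yl tert-butyl carbonate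
Conditions: Boc2O, DMAP (cat.), CH2Cl2, 0 °C
Reagents that add atoms: di-tert-butyl dicarbonate, CC(C)(C)OC(=O)OC(=O)OC(C)(C)C
Why: DMAP-catalysed O-acylation turns the propargylic alcohol into the carbonate that a copper acetylide can expel, under conditions mild enough for the electron-rich benzylic position.

**Step 3**
Reactants: 4 rac-1-[3,4-bis(benzyloxy)phenyl]prop-2-yn-1-yl tert-butyl carbonate; 5 3-(benzyloxy)phenol
Product: 6 (S)-1-(benzyloxy)-3-({1-[3,4-bis(benzyloxy)phenyl]prop-2-yn-1-yl}oxy)benzene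
Conditions: (CuOTf)2·C6H6 (5 mol%), (R,R)-Ph-pybox (12 mol%), iPr2NEt, THF, −20 °C
Reagents that add atoms: none
Why: Copper-catalysed enantioselective propargylic etherification: the copper acetylide of 4 expels tert-butyl carbonate to give a planar copper allenylidene common to both enantiomers of 4, and the phenol oxygen adds to its γ-carbon on the face left open by the pybox ligand, which sets the (S) centre that becomes C2 of ring C, while amine base and low temperature favour O- over C-attack.

**Step 4**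
Reactants: 7 4-iodoresorcinol
Product: 9 tert-butyl{4-iodo-3-[(triisopropylsilyl)oxy]phenoxy}dimethylsilane, via monosilyl ether 8 (not isolated)
Conditions: TBSCl (1.0 equiv), imidazole, CH2Cl2, −40 → 0 °C; then TIPSOTf, 2,6-lutidine, 0 °C → rt
Reagents that add atoms: tert-butyldimethylsilyl chloride, CC(C)(C)[Si](C)(C)Cl; triisopropylsilyl triflate, CC(C)[Si](C(C)C)(C(C)C)OS(=O)(=O)C(F)(F)F
Why: Sterically controlled silylation: the bulky silyl chloride should take the hydroxyl para to iodine, the hydroxyl flanked by iodine then needs the silyl triflate, and this gives the future O1 of ring D a labile TBS group and the future O7 a robust TIPS group in one flask.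

**Step 5**
Reactants: 6 (S)-1-(benzyloxy)-3-({1-[3,4-bis(benzyloxy)phenyl]prop-2-yn-1-yl}oxy)benzene; 9 tert-butyl{4-iodo-3-[(triisopropylsilyl)oxy]phenoxy}dimethylsilane
Product: 11 4-{(3R)-3-[3-(benzyloxy)phenoxy]-3-[3,4-bis(benzyloxy)phenyl]prop-1-yn-1-yl}-3-[(triisopropylsilyl)oxy]phenol, via bis-silyl arylalkyne 10 (not isolated)
Conditions: Pd(PPh3)4 (5 mol%), pyrrolidine, THF, 40 °C; then K2CO3, MeOH, 0 °C → rt
Reagents that add atoms: none
Why: Copper-free Sonogashira coupling of the aryl iodide with the terminal alkyne makes the future C4(ring C)–C6(ring D) bond as an aryl–alkynyl bond without a copper acetylide that could ionize the propargylic ether, the stereocentre is untouched (its descriptor becomes (R) only by the priority rules), and carbonate in methanol then cleaves the unhindered aryl TBS ether much faster than the aryl TIPS ether.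

**Step 6**
Reactants: 11 4-{(3R)-3-[3-(benzyloxy)phenoxy]-3-[3,4-bis(benzyloxy)phenyl]prop-1-yn-1-yl}-3-[(triisopropylsilyl)oxy]phenol; 4 rac-1-[3,4-bis(benzyloxy)phenyl]prop-2-yn-1-yl tert-butyl carbonate
Product: 12 triisopropyl[5-{[(1S)-1-[3,4-bis(benzyloxy)phenyl]prop-2-yn-1-yl]oxy}-2-{(3R)-3-[3-(benzyloxy)phenoxy]-3-[3,4-bis(benzyloxy)phenyl]prop-1-yn-1-yl}phenoxy]silane
Conditions: (CuOTf)2·C6H6 (5 mol%), (R,R)-Ph-pybox (12 mol%), iPr2NEt, THF, −20 °C
Reagents that add atoms: none
Why: Second copper-catalysed enantioselective propargylic etherification with the same ligand: only the terminal alkyne of 4 can form the allenylidene, so the internal alkyne and the existing centre of 11 are bystanders, and the catalyst sets the new (S) centre that becomes C2 of ring F.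

**Step 7**
Reactants: 12 triisopropyl[5-{[(1S)-1-[3,4-bis(benzyloxy)phenyl]prop-2-yn-1-yl]oxy}-2-{(3R)-3-[3-(benzyloxy)phenoxy]-3-[3,4-bis(benzyloxy)phenyl]prop-1-yn-1-yl}phenoxy]silane
Product: 14 (2S)-7-(benzyloxy)-2-[3,4-bis(benzyloxy)phenyl]-4-{(2S)-2-[3,4-bis(benzyloxy)phenyl]-7-[(triisopropylsilyl)oxy]-2H-chromen-6-yl}-2H-chromene, via monocyclized flavene 13 (not isolated)
Conditions: Ph3PAuNTf2 (5 mol%), 2,6-di-tert-butylpyridine (10 mol%), 4 Å MS, CH2Cl2, 0 °C → rt, dark
Reagents that add atoms: none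
Why: Cationic monovalent gold binds each alkyne, the ortho carbon of the neighbouring aryl ether attacks the activated alkyne anti to the metal, and rearomatization with protodeauration of the vinylgold species releases a 2H-chromene and the catalyst, the terminal alkyne being expected to react first (13) and the arylalkyne second. The closest known reaction type is the gold- or platinum-catalysed intramolecular hydroarylation of aryl propargyl ethers to 2H-chromenes, which is established for terminal and for aryl-substituted alkynes. Ring F closes in the 6-endo-dig mode by attack of C4a of ring D on the terminal alkyne carbon, which becomes C4, and ring C closes in the 6-endo-dig mode by attack of C4a of ring A on the alkyne carbon that bears ring D. No stereocentre is created; the two carbinol centres stay out of the bond reorganization and become the (2S) centres of the flavenes (change of descriptor by priority only), and the buffered, non-protic medium is chosen to keep their benzylic C–O bonds from ionizing. Regioselectivity is needed at both arenes: in ring D the carbon para to O7 is attacked because the other ortho carbon lies between O1 and the bulky OTIPS group, and in ring A closure between the two oxygens would force the benzyloxy group into a peri clash with ring D. Chemoselectivity in the arylalkyne comes from ring D itself, whose O1 and O7 donate into the alkyne and place the positive charge on the carbon bonded to ring D, exactly where ring A must attack, while the TIPS group on O7 cannot migrate and so blocks benzofuran formation.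

**Step 8**
Reactants: 14 (2S)-7-(benzyloxy)-2-[3,4-bis(benzyloxy)phenyl]-4-{(2S)-2-[3,4-bis(benzyloxy)phenyl]-7-[(triisopropylsilyl)oxy]-2H-chromen-6-yl}-2H-chromene
Product: 16 (2R,3S,4S)-7-(benzyloxy)-2-[3,4-bis(benzyloxy)phenyl]-4-{(2R,3S)-2-[3,4-bis(benzyloxy)phenyl]-3-hydroxy-7-[(triisopropylsilyl)oxy]chroman-6-yl}chroman-3-ol, via bis-alkylborane 15 (not isolated)
Conditions: BH3·SMe2 (excess), THF, 0 °C → rt; then aq NaOH, H2O2, 0 °C
Reagents that add atoms: hydrogen peroxide, OO; borane dimethyl sulfide, [BH3-][S+](C)C (its boron stays only in 15)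
Why: Hydroboration–oxidation of flav-3-enes: borane adds syn across each C3=C4 bond from the face opposite the C2 aryl group with boron on C3, and oxidation with retention gives the 2,3-trans alcohols, while in ring C the syn-delivered hydrogen at C4 leaves ring D trans to the 3-hydroxyl, so that C3 and C4 of the upper unit and C3 of the lower unit are set by the two C2 centres.

**Step 9**
Reactants: 16 (2R,3S,4S)-7-(benzyloxy)-2-[3,4-bis(benzyloxy)phenyl]-4-{(2R,3S)-2-[3,4-bis(benzyloxy)phenyl]-3-hydroxy-7-[(triisopropylsilyl)oxy]chroman-6-yl}chroman-3-ol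
Product: 17 (2R,3S,4R)-7-(benzyloxy)-2-[3,4-bis(benzyloxy)phenyl]-4-{(2R,3S)-2-[3,4-bis(benzyloxy)phenyl]-3,7-dihydroxychroman-6-yl}chroman-3-ol
Conditions: TBAF, AcOH, THF, 0 °C
Reagents that add atoms: none
Why: Fluoride cleaves the aryl silyl ether and acetic acid buffers the phenoxide, so that no stereocentre is touched (the C4 descriptor changes by priority only).

**Step 10**
Reactants: 17 (2R,3S,4R)-7-(benzyloxy)-2-[3,4-bis(benzyloxy)phenyl]-4-{(2R,3S)-2-[3,4-bis(benzyloxy)phenyl]-3,7-dihydroxychroman-6-yl}chroman-3-ol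
Product: 18 (2R,3S,4R)-2-(3,4-dihydroxyphenyl)-4-[(2R,3S)-2-(3,4-dihydroxyphenyl)-3,7-dihydroxychroman-6-yl]chromane-3,7-diol
Conditions: H2 (1 atm), Pd(OH)2/C, THF/MeOH, rt
Reagents that add atoms: none
Why: Hydrogenolysis of the five benzyl ethers under neutral conditions at room temperature should leave the ring C2–O1 bonds and the C4–C6 interflavan bond intact and give the free polyphenol.

**Compound list**

1 | 3,4-bis(benzyloxy)benzaldehyde | O=Cc1ccc(OCc2ccccc2)c(OCc2ccccc2)c1 | starting material
2 | ethynylmagnesium bromide | C#C[Mg]Br | starting material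
3 | rac-1-[3,4-bis(benzyloxy)phenyl]prop-2-yn-1-ol | C#CC(O)c1ccc(OCc2ccccc2)c(OCc2ccccc2)c1 | intermediate
4 | rac-1-[3,4-bis(benzyloxy)phenyl]prop-2-yn-1-yl tert-butyl carbonate | C#CC(OC(=O)OC(C)(C)C)c1ccc(OCc2ccccc2)c(OCc2ccccc2)c1 | intermediate
5 | 3-(benzyloxy)phenol | Oc1cccc(OCc2ccccc2)c1 | starting material
6 | (S)-1-(benzyloxy)-3-({1-[3,4-bis(benzyloxy)phenyl]prop-2-yn-1-yl}oxy)benzene | C#C[C@H](Oc1cccc(OCc2ccccc2)c1)c1ccc(OCc2ccccc2)c(OCc2ccccc2)c1 | intermediate
7 | 4-iodoresorcinol (4-iodobenzene-1,3-diol) | Oc1ccc(I)c(O)c1 | starting material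
8 | 5-[(tert-butyldimethylsilyl)oxy]-2-iodophenol (formed in the flask) | CC(C)(C)[Si](C)(C)Oc1ccc(I)c(O)c1 | intermediate
9 | tert-butyl{4-iodo-3-[(triisopropylsilyl)oxy]phenoxy}dimethylsilane | CC(C)(C)[Si](C)(C)Oc1ccc(I)c(O[Si](C(C)C)(C(C)C)C(C)C)c1 | intermediate
10 | tert-butyl(4-{(3R)-3-[3-(benzyloxy)phenoxy]-3-[3,4-bis(benzyloxy)phenyl]prop-1-yn-1-yl}-3-[(triisopropylsilyl)oxy]phenoxy)dimethylsilane (formed in the flask) | CC(C)(C)[Si](C)(C)Oc1ccc(C#C[C@H](Oc2cccc(OCc3ccccc3)c2)c2ccc(OCc3ccccc3)c(OCc3ccccc3)c2)c(O[Si](C(C)C)(C(C)C)C(C)C)c1 | intermediate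
11 | 4-{(3R)-3-[3-(benzyloxy)phenoxy]-3-[3,4-bis(benzyloxy)phenyl]prop-1-yn-1-yl}-3-[(triisopropylsilyl)oxy]phenol | Oc1ccc(C#C[C@H](Oc2cccc(OCc3ccccc3)c2)c2ccc(OCc3ccccc3)c(OCc3ccccc3)c2)c(O[Si](C(C)C)(C(C)C)C(C)C)c1 | intermediate
12 | triisopropyl[5-{[(1S)-1-[3,4-bis(benzyloxy)phenyl]prop-2-yn-1-yl]oxy}-2-{(3R)-3-[3-(benzyloxy)phenoxy]-3-[3,4-bis(benzyloxy)phenyl]prop-1-yn-1-yl}phenoxy]silane (diyne) | C#C[C@H](Oc1ccc(C#C[C@H](Oc2cccc(OCc3ccccc3)c2)c2ccc(OCc3ccccc3)c(OCc3ccccc3)c2)c(O[Si](C(C)C)(C(C)C)C(C)C)c1)c1ccc(OCc2ccccc2)c(OCc2ccccc2)c1 | intermediate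
13 | (2S)-6-{(3R)-3-[3-(benzyloxy)phenoxy]-3-[3,4-bis(benzyloxy)phenyl]prop-1-yn-1-yl}-2-[3,4-bis(benzyloxy)phenyl]-7-[(triisopropylsilyl)oxy]-2H-chromene (ring F closed; formed in the flask) | C(c1ccccc1)Oc1cccc(c1)O[C@H](c1ccc(OCc2ccccc2)c(OCc2ccccc2)c1)C#Cc1cc2c(cc1O[Si](C(C)C)(C(C)C)C(C)C)O[C@H](c1ccc(OCc3ccccc3)c(OCc3ccccc3)c1)C=C2 | intermediate
14 | (2S)-7-(benzyloxy)-2-[3,4-bis(benzyloxy)phenyl]-4-{(2S)-2-[3,4-bis(benzyloxy)phenyl]-7-[(triisopropylsilyl)oxy]-2H-chromen-6-yl}-2H-chromene (bis-flav-3-ene) | C(c1ccccc1)Oc1ccc2c(c1)O[C@H](c1ccc(OCc3ccccc3)c(OCc3ccccc3)c1)C=C2c1cc2c(cc1O[Si](C(C)C)(C(C)C)C(C)C)O[C@H](c1ccc(OCc3ccccc3)c(OCc3ccccc3)c1)C=C2 | intermediate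
15 | bis-alkylborane: BH2 groups on C3 of rings C and F in place of the two 3-hydroxyls of 16, same configuration (formed in the flask) | C(c1ccccc1)Oc1ccc2c(c1)O[C@H](c1ccc(OCc3ccccc3)c(OCc3ccccc3)c1)[C@@H](B)[C@@H]2c1cc2c(cc1O[Si](C(C)C)(C(C)C)C(C)C)O[C@H](c1ccc(OCc3ccccc3)c(OCc3ccccc3)c1)[C@@H](B)C2 | intermediate
16 | (2R,3S,4S)-7-(benzyloxy)-2-[3,4-bis(benzyloxy)phenyl]-4-{(2R,3S)-2-[3,4-bis(benzyloxy)phenyl]-3-hydroxy-7-[(triisopropylsilyl)oxy]chroman-6-yl}chroman-3-ol (upper unit 2,3-trans-3,4-trans; lower unit 2,3-trans) | C(c1ccccc1)Oc1ccc2c(c1)O[C@H](c1ccc(OCc3ccccc3)c(OCc3ccccc3)c1)[C@@H](O)[C@@H]2c1cc2c(cc1O[Si](C(C)C)(C(C)C)C(C)C)O[C@H](c1ccc(OCc3ccccc3)c(OCc3ccccc3)c1)[C@@H](O)C2 | intermediate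
17 | (2R,3S,4R)-7-(benzyloxy)-2-[3,4-bis(benzyloxy)phenyl]-4-{(2R,3S)-2-[3,4-bis(benzyloxy)phenyl]-3,7-dihydroxychroman-6-yl}chroman-3-ol | C(c1ccccc1)Oc1ccc2c(c1)O[C@H](c1ccc(OCc3ccccc3)c(OCc3ccccc3)c1)[C@@H](O)[C@@H]2c1cc2c(cc1O)O[C@H](c1ccc(OCc3ccccc3)c(OCc3ccccc3)c1)[C@@H](O)C2 | intermediate
18 | (2R,3S,4R)-2-(3,4-dihydroxyphenyl)-4-[(2R,3S)-2-(3,4-dihydroxyphenyl)-3,7-dihydroxychroman-6-yl]chromane-3,7-diol | Oc1ccc2c(c1)O[C@H](c1ccc(O)c(O)c1)[C@@H](O)[C@@H]2c1cc2c(cc1O)O[C@H](c1ccc(O)c(O)c1)[C@@H](O)C2 | target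

**Step count and risks**

Total steps: 10. Longest linear sequence: 9 (steps 1, 2, 3, 5, 6, 7, 8, 9, 10).

Steps most likely to fail:

Step 7. The arylalkyne half may cyclize slowly or be diverted (hydration, attack of the silyloxy oxygen of ring D, ionization of the benzylic propargylic C–O bonds with loss of configuration at the future C2 centres), while the first-formed flavene degrades on long exposure to the catalyst. The fallback sets out from compound 6 and comes back at compound 18. Each pyran ring is still closed by 6-endo-dig hydroarylation of a terminal alkyne ether, the simplest case, but the interflavan bond is made by flavan-4-yl cation chemistry instead of through an arylalkyne. Compound 6 with Ph3PAuNTf2 in CH2Cl2 should give (2S)-7-(benzyloxy)-2-[3,4-bis(benzyloxy)phenyl]-2H-chromene F1. Hydroboration–oxidation of one portion (BH3·SMe2, then NaOH, H2O2) should give the 2,3-trans alcohol (2R,3S)-7-(benzyloxy)-2-[3,4-bis(benzyloxy)phenyl]chroman-3-ol F2. Dihydroxylation of the other portion with OsO4 (cat.) and NMO, anti to the C2 aryl group, should give the 2,3-trans-3,4-cis diol (2R,3S,4S)-7-(benzyloxy)-2-[3,4-bis(benzyloxy)phenyl]chromane-3,4-diol F3. Ionization of F3 at C4 with BF3·OEt2 in CH2Cl2 at −78 °C in the presence of an excess of F2 should let C6 of F2 (para to O1, ortho to O7; C8 is flanked by both oxygens) attack the cation anti to the 3-hydroxyl, to give the 3,4-trans-linked hexa-O-benzyl dimer F4. Hydrogenolysis (H2, Pd(OH)2/C) then gives 18. This path also removes the hydroboration of the hindered arylalkene from the route.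

Step 6. On the advanced phenol 11 the copper allenylidene may be captured at an ortho carbon instead of at oxygen, or background ionization of the electron-rich carbonate may erode catalyst control over the new centre, which would give diastereomer mixtures. The fallback sets out from compounds 3 and 11 and comes back at compound 12, with the centre set by resolution and inversion instead of by the copper catalyst. Racemic 3 is acylated with vinyl acetate and immobilized Candida antarctica lipase B, which by the usual enantiopreference of lipases for secondary alcohols should convert the (R)-enantiomer into (R)-1-[3,4-bis(benzyloxy)phenyl]prop-2-yn-1-yl acetate F5. Methanolysis (K2CO3, MeOH) gives (R)-1-[3,4-bis(benzyloxy)phenyl]prop-2-yn-1-ol F6. Mitsunobu etherification of 11 with F6 (PPh3, DIAD, toluene, −20 °C) should proceed at oxygen with inversion to give 12. If the enzyme prefers the other enantiomer, the unreacted alcohol is used instead.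

Step 5. Oxidative addition at the iodide flanked by the OTIPS group may be slow, so that amine-promoted side reactions of 6 (alkyne oligomerization, erosion of the propargylic centre) or early, unselective loss of silyl groups take over. The fallback sets out from compounds 6 and 9 and comes back at compound 10, with a Stille coupling in place of the Sonogashira coupling. Compound 6 is deprotonated at the alkyne (n-BuLi, THF, −78 °C) and quenched with Bu3SnCl to give tributyl{(3R)-3-[3-(benzyloxy)phenoxy]-3-[3,4-bis(benzyloxy)phenyl]prop-1-yn-1-yl}stannane F7. Coupling of F7 with 9 under neutral, amine-free and copper-free conditions (Pd(PPh3)4, toluene, 60 °C) should give 10, which is methanolysed to 11 as in step 5.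

**Further compounds**

F1 | step 7 | (2S)-7-(benzyloxy)-2-[3,4-bis(benzyloxy)phenyl]-2H-chromene | C(c1ccccc1)Oc1ccc2c(c1)O[C@H](c1ccc(OCc3ccccc3)c(OCc3ccccc3)c1)C=C2
F2 | step 7 | (2R,3S)-7-(benzyloxy)-2-[3,4-bis(benzyloxy)phenyl]chroman-3-ol | C(c1ccccc1)Oc1ccc2c(c1)O[C@H](c1ccc(OCc3ccccc3)c(OCc3ccccc3)c1)[C@@H](O)C2
F3 | step 7 | (2R,3S,4S)-7-(benzyloxy)-2-[3,4-bis(benzyloxy)phenyl]chromane-3,4-diol | C(c1ccccc1)Oc1ccc2c(c1)O[C@H](c1ccc(OCc3ccccc3)c(OCc3ccccc3)c1)[C@@H](O)[C@H]2O
F4 | step 7 | (2R,3S,4S)-7-(benzyloxy)-2-[3,4-bis(benzyloxy)phenyl]-4-{(2R,3S)-7-(benzyloxy)-2-[3,4-bis(benzyloxy)phenyl]-3-hydroxychroman-6-yl}chroman-3-ol (hexa-O-benzyl dimer) | C(c1ccccc1)Oc1ccc2c(c1)O[C@H](c1ccc(OCc3ccccc3)c(OCc3ccccc3)c1)[C@@H](O)[C@@H]2c1cc2c(cc1OCc1ccccc1)O[C@H](c1ccc(OCc3ccccc3)c(OCc3ccccc3)c1)[C@@H](O)C2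
F5 | step 6 | (R)-1-[3,4-bis(benzyloxy)phenyl]prop-2-yn-1-yl acetate | C#C[C@@H](OC(C)=O)c1ccc(OCc2ccccc2)c(OCc2ccccc2)c1
F6 | step 6 | (R)-1-[3,4-bis(benzyloxy)phenyl]prop-2-yn-1-ol | C#C[C@@H](O)c1ccc(OCc2ccccc2)c(OCc2ccccc2)c1
F7 | step 5 | tributyl{(3R)-3-[3-(benzyloxy)phenoxy]-3-[3,4-bis(benzyloxy)phenyl]prop-1-yn-1-yl}stannane | CCCC[Sn](CCCC)(CCCC)C#C[C@H](Oc1cccc(OCc2ccccc2)c1)c1ccc(OCc2ccccc2)c(OCc2ccccc2)c1
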